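**Retrosynthetic overview**
- Target 24 is cut at the C6' ester C–O bond to R-marmin 22 and linoleic acid 23. Marmin 22 is cut at the C1'–O7 allyl aryl ether bond to triol 20 and umbelliferone 21.
- The strategy rests on the trisubstituted E C2'=C3' alkene, whose C3' methyl is cis to C1'. Triol 20 is therefore cut at C3'–CH3 and C2'–C1' to the terminal alkyne of diol 14, trimethylaluminium 15 and formaldehyde 16 (syn methylmetalation, then one-carbon capture at C2').
- Diol 14 is cut at C4'–C5' to the O-silylated epoxide 10 and the propargylic anion of 1-(trimethylsilyl)propyne 11. Epoxide 10 comes from methyl (R)-glycerate acetonide 1, which supplies the only stereocentre (C6'); C7' gets its two methyls by double Grignard addition.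
- No ring is built. The benzene and pyranone rings of the coumarin are bought intact in 21, and the oxirane of 8 and 10 is only a transient electrophile.

Key step: step 8

Remark: paraformaldehyde is counted as its monomer, the in-flask aluminium species 17–19 are drawn in their simplest monomeric form although they will be aggregated, and reagents whose atoms enter a product are numbered like starting materials.

**Route**

Step 1
Reactants: 1 methyl (4R)-2,2-dimethyl-1,3-dioxolane-4-carboxylate; 2 methylmagnesium bromide
Product: 4 2-[(4R)-2,2-dimethyl-1,3-dioxolan-4-yl]propan-2-ol, via methyl ketone 3 (not isolated)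
Conditions: MeMgBr (3 equiv), THF, 0 °C → rt; then H2O/aq NH4Cl
Reagents that add atoms: methylmagnesium bromide (2), C[Mg]Br
Why: Double Grignard addition to the ester through ketone 3 is a standard way to a dimethyl carbinol, and the C4 stereocentre, which comes from the chiral pool, should survive because carbonyl addition at low temperature outpaces enolisation.

Step 2
Reactants: 4 2-[(4R)-2,2-dimethyl-1,3-dioxolan-4-yl]propan-2-ol
Product: 5 (2R)-3-methylbutane-1,2,3-triol
Conditions: Dowex 50WX8 (H+ form), THF–H2O, 40 °C; filter, concentrate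
Reagents that add atoms: none
Why: Acid-catalysed acetal hydrolysis frees the 1,2-diol without breaking the C–O bond at the stereocentre, and the resin is filtered off so that the water-soluble triol needs no extraction.

Step 3
Reactants: 5 (2R)-3-methylbutane-1,2,3-triol; 6 4-methylbenzenesulfonyl chloride
Product: 7 (2R)-2,3-dihydroxy-3-methylbutyl 4-methylbenzenesulfonate
Conditions: TsCl (1.05 equiv), pyridine, CH2Cl2, −10 → 0 °C
Reagents that add atoms: 4-methylbenzenesulfonyl chloride (6), Cc1ccc(cc1)S(Cl)(=O)=O
Why: Selective sulfonylation should take place at the primary hydroxyl, since the secondary one is flanked by a fully substituted carbon and the tertiary one is inert under these conditions.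

Step 4
Reactants: 7 (2R)-2,3-dihydroxy-3-methylbutyl 4-methylbenzenesulfonate
Product: 8 2-[(2R)-oxiran-2-yl]propan-2-ol
Conditions: K2CO3 (1.5 equiv), MeOH, 0 °C, short contact; Et2O, filter, concentrate cold (volatile)
Reagents that add atoms: none
Why: Intramolecular Williamson etherification (3-exo-tet) of the secondary alkoxide onto the primary tosylate closes the oxirane with the stereocentre retained, because its C–O bond is kept, and the short contact at 0 °C limits Payne isomerisation.

Step 5
Reactants: 8 2-[(2R)-oxiran-2-yl]propan-2-ol; 9 chlorotriethylsilane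
Product: 10 triethyl({2-[(2R)-oxiran-2-yl]propan-2-yl}oxy)silane
Conditions: TESCl (1.3 equiv), imidazole, DMAP (cat.), DMF, 0 °C → rt
Reagents that add atoms: chlorotriethylsilane (9), CC[Si](Cl)(CC)CC
Why: Silyl ether formation at the tertiary hydroxyl removes the neighbouring alkoxide that could trigger Payne rearrangement or consume organolithium in the next step, and it makes the epoxide less volatile.

Step 6
Reactants: 10 triethyl({2-[(2R)-oxiran-2-yl]propan-2-yl}oxy)silane; 11 1-(trimethylsilyl)propyne
Product: 13 (3R)-2-methyl-2-[(triethylsilyl)oxy]-7-(trimethylsilyl)hept-6-yn-3-ol, via lithiated silylpropyne 12 (not isolated)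
Conditions: 11 (1.5 equiv), n-BuLi, TMEDA, THF, −78 → 0 °C; then 10, DMPU, −78 °C → rt; H2O
Reagents that add atoms: 1-(trimethylsilyl)propyne (11), C[Si](C)(C)C#CC
Why: SN2 opening of the terminal epoxide at its CH2 carbon by the propargylic organolithium 12, whose C-silyl group blocks the acetylenic end, forms the C4–C5 bond without touching C3, and a possible O-to-O silyl shift in the alkoxide is harmless because both silyl groups are removed next.

Step 7
Reactants: 13 (3R)-2-methyl-2-[(triethylsilyl)oxy]-7-(trimethylsilyl)hept-6-yn-3-ol
Product: 14 (3R)-2-methylhept-6-yne-2,3-diol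
Conditions: TBAF (3 equiv), THF, 0 °C → rt
Reagents that add atoms: none
Why: Fluoride-mediated desilylation cleaves the alkynyl C–Si bond and the tertiary O–Si bond in one operation to give the free alkyne diol.

Step 8
Reactants: 14 (3R)-2-methylhept-6-yne-2,3-diol; 15 trimethylaluminium; 16 formaldehyde (as paraformaldehyde)
Product: 20 (2E,6R)-3,7-dimethyloct-2-ene-1,6,7-triol, via aluminium dialkoxide 17 (not isolated), via alkenylalane 18 (not isolated), via lithium alanate 19 (not isolated)
Conditions: AlMe3 (5 equiv), Cp2ZrCl2 (0.5 equiv), CH2Cl2, 0 °C; add 14 (CH4 evolution), rt, 16 h; remove volatiles in vacuo; hexane–THF, n-BuLi (ca. 3 equiv), −78 → 0 °C; (CH2O)n (excess), 0 °C → rt; aq Rochelle salt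
Reagents that add atoms: trimethylaluminium (15), C[Al](C)C; formaldehyde (16), C=O
Why: This is a Negishi zirconium-catalysed methylalumination followed by hydroxymethylation of the alanate: the two hydroxyls of 14 are first masked in situ as aluminium alkoxides (17), then the methylzirconocene–aluminium species adds methyl and metal syn across the terminal alkyne through a four-centre transition state, methyl to the internal carbon and metal to the terminal carbon, to give the (E)-alkenylalane 18 after Zr-to-Al exchange. n-BuLi converts 18 into the more nucleophilic alanate 19, whose alkenyl group adds to formaldehyde with retention at the sp2 carbon, so that the C3'–CH3 and C2'–C1' bonds of 20 are made in one pot. The closest known reaction type is the carboalumination, ate-complex, paraformaldehyde sequence that turns terminal alkynes, including alkynols run as their aluminium alkoxides, into (E)-3-methylalk-2-en-1-ols. No ring is closed and no stereocentre is created; C6 of 20 lies three carbons from the alkyne and is not touched. The step needs regioselectivity (metal at the terminus) and syn stereospecificity; the unhindered terminal alkyne and the stereoretentive replacement of C–Al by C–C secure both, so the methyl ends up cis to C1' and the alkene is E.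

Step 9
Reactants: 20 (2E,6R)-3,7-dimethyloct-2-ene-1,6,7-triol; 21 umbelliferone (7-hydroxy-2H-chromen-2-one)
Product: 22 R-marmin, 7-{[(2E,6R)-6,7-dihydroxy-3,7-dimethyloct-2-en-1-yl]oxy}-2H-chromen-2-one
Conditions: 21 (1.0 equiv), PPh3 (1.1 equiv), DIAD (1.1 equiv, added last), THF, 0 °C → rt
Reagents that add atoms: umbelliferone (21), O=c1ccc2ccc(O)cc2o1
Why: In this Mitsunobu etherification the primary allylic hydroxyl should be activated far faster than the secondary and tertiary hydroxyls next to the fully substituted C7, and the acidic phenol 21 displaces the oxyphosphonium by SN2 at C1 with the E alkene kept.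

Step 10
Reactants: 22 R-marmin; 23 linoleic acid, (9Z,12Z)-octadeca-9,12-dienoic acid
Product: 24 R-(+)-marmin-6'-linoleate, (3R,6E)-2-hydroxy-2,6-dimethyl-8-[(2-oxo-2H-chromen-7-yl)oxy]oct-6-en-3-yl (9Z,12Z)-octadeca-9,12-dienoate
Conditions: 23 (1.2 equiv), DCC (1.3 equiv), DMAP (0.2 equiv), CH2Cl2, 0 °C → rt, Ar, dark
Reagents that add atoms: linoleic acid (23), CCCCC/C=C\C/C=C\CCCCCCCC(=O)O
Why: Steglich esterification should acylate the secondary C6' hydroxyl while the tertiary C7' hydroxyl is too hindered to react, and the mild conditions keep the skipped Z,Z-diene and the C6' configuration, since no bond at the stereocentre is broken.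

**Compound list**

1 | methyl (4R)-2,2-dimethyl-1,3-dioxolane-4-carboxylate | CC1(C)OC[C@@H](O1)C(=O)OC | starting material
2 | methylmagnesium bromide | C[Mg]Br | starting material
3 | 1-[(4R)-2,2-dimethyl-1,3-dioxolan-4-yl]ethan-1-one (methyl ketone, not isolated) | CC1(C)OC[C@@H](O1)C(C)=O | intermediate
4 | 2-[(4R)-2,2-dimethyl-1,3-dioxolan-4-yl]propan-2-ol | CC1(C)OC[C@@H](O1)C(C)(C)O | intermediate
5 | (2R)-3-methylbutane-1,2,3-triol | OC[C@@H](O)C(C)(C)O | intermediate
6 | 4-methylbenzenesulfonyl chloride | Cc1ccc(cc1)S(Cl)(=O)=O | starting material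
7 | (2R)-2,3-dihydroxy-3-methylbutyl 4-methylbenzenesulfonate | Cc1ccc(cc1)S(=O)(=O)OC[C@@H](O)C(C)(C)O | intermediate
8 | 2-[(2R)-oxiran-2-yl]propan-2-ol | CC(C)(O)[C@H]1CO1 | intermediate
9 | chlorotriethylsilane | CC[Si](Cl)(CC)CC | starting material
10 | triethyl({2-[(2R)-oxiran-2-yl]propan-2-yl}oxy)silane | CC[Si](CC)(CC)OC(C)(C)[C@H]1CO1 | intermediate
11 | 1-(trimethylsilyl)propyne | C[Si](C)(C)C#CC | starting material
12 | 3-lithio-1-(trimethylsilyl)propyne (not isolated) | [Li]CC#C[Si](C)(C)C | intermediate
13 | (3R)-2-methyl-2-[(triethylsilyl)oxy]-7-(trimethylsilyl)hept-6-yn-3-ol | CC[Si](CC)(CC)OC(C)(C)[C@H](O)CCC#C[Si](C)(C)C | intermediate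
14 | (3R)-2-methylhept-6-yne-2,3-diol | O[C@H](CCC#C)C(C)(C)O | intermediate
15 | trimethylaluminium | C[Al](C)C | starting material
16 | formaldehyde (used as paraformaldehyde) | C=O | starting material
17 | bis(dimethylaluminium) dialkoxide of 14 (not isolated) | C[Al](C)O[C@H](CCC#C)C(C)(C)O[Al](C)C | intermediate
18 | (E)-alkenyldimethylalane from 17 (not isolated) | C[Al](C)O[C@H](CC/C(C)=C/[Al](C)C)C(C)(C)O[Al](C)C | intermediate
19 | lithium (E)-alkenyl(butyl)dimethylaluminate from 18 (not isolated) | C[Al](C)O[C@H](CC/C(C)=C/[Al-](C)(C)CCCC)C(C)(C)O[Al](C)C.[Li+] | intermediate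
20 | (2E,6R)-3,7-dimethyloct-2-ene-1,6,7-triol | O[C@H](CC/C(C)=C/CO)C(C)(C)O | intermediate
21 | umbelliferone (7-hydroxy-2H-chromen-2-one) | O=c1ccc2ccc(O)cc2o1 | starting material
22 | R-marmin, 7-{[(2E,6R)-6,7-dihydroxy-3,7-dimethyloct-2-en-1-yl]oxy}-2H-chromen-2-one | O[C@H](CC/C(C)=C/COc1ccc2ccc(=O)oc2c1)C(C)(C)O | intermediate
23 | linoleic acid, (9Z,12Z)-octadeca-9,12-dienoic acid | CCCCC/C=C\C/C=C\CCCCCCCC(=O)O | starting material
24 | R-(+)-marmin-6'-linoleate | CCCCC/C=C\C/C=C\CCCCCCCC(=O)O[C@H](CC/C(C)=C/COc1ccc2ccc(=O)oc2c1)C(C)(C)O | target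

**Step count**
Total: 10 steps. Longest linear sequence: 10 steps (1 → 24).

**Steps most likely to fail**

Step 8. The capture of the alkenyl–aluminium bond by formaldehyde may be inefficient, because the aluminium alkoxides and residual methylaluminium compete for n-BuLi; the alkenylalane would then be protonated on work-up instead of hydroxymethylated. The fallback sets out from 14 and brings in C1' as carbon monoxide. The same methylalumination is run through 17 and 18, but 18 is quenched with iodine (THF, −30 → 0 °C), which cleaves the alkenyl–Al bond with retention and ignores the alkoxides, to give (3R,6E)-7-iodo-2,6-dimethylhept-6-ene-2,3-diol F1. Palladium-catalysed methoxycarbonylation (Pd(PPh3)2Cl2 cat., CO 1 atm, MeOH, Et3N, DMF, 50 °C) should give methyl (2E,6R)-6,7-dihydroxy-3,7-dimethyloct-2-enoate F2 with the geometry kept. Reduction with excess DIBAL-H (CH2Cl2, −78 °C) comes back to the route at 20.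

Step 9. The phosphonium reagent may engage the vicinal diol (dioxaphosphorane and epoxide formation), or the activated allylic system may react by SN2' or elimination instead of clean SN2 etherification. The fallback sets out from 20 and reverses the activation. Corey–Kim chlorination (NCS, Me2S, CH2Cl2, −20 → 0 °C), which is selective for allylic hydroxyls, should give (3R,6E)-8-chloro-2,6-dimethyloct-6-ene-2,3-diol F3. Williamson etherification of F3 with umbelliferone 21 (K2CO3, acetone or DMF, rt → 50 °C) comes back to the route at 22.

Step 6. The opening may be slow or unselective: the propargyl anion is ambident (allenyl products), and it can act as a base on the hindered silyloxy epoxide. The fallback sets out from 10 and builds the alkyne afterwards by one-carbon homologation.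
- Lithioacetonitrile (MeCN, n-BuLi, THF, −78 °C → rt), a small non-ambident carbanion, should open 10 to (4R)-4-hydroxy-5-methyl-5-[(triethylsilyl)oxy]hexanenitrile F4.
- DIBAL-H (toluene, −78 °C, mild aqueous acid work-up) should give the lactol (5R)-5-{2-[(triethylsilyl)oxy]propan-2-yl}oxolan-2-ol F5.
- Ohira–Bestmann homologation (dimethyl (1-diazo-2-oxopropyl)phosphonate, K2CO3, MeOH, rt) should give (3R)-2-methyl-2-[(triethylsilyl)oxy]hept-6-yn-3-ol F6.
- TBAF (THF) comes back to the route at 14. Loss of the silyl group earlier in this detour is harmless, since 14 is the free diol.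

**Further compounds**

F1 | step 8 | (3R,6E)-7-iodo-2,6-dimethylhept-6-ene-2,3-diol | O[C@H](CC/C(C)=C/I)C(C)(C)O
F2 | step 8 | methyl (2E,6R)-6,7-dihydroxy-3,7-dimethyloct-2-enoate | O[C@H](CC/C(C)=C/C(=O)OC)C(C)(C)O
F3 | step 9 | (3R,6E)-8-chloro-2,6-dimethyloct-6-ene-2,3-diol | O[C@H](CC/C(C)=C/CCl)C(C)(C)O
F4 | step 6 | (4R)-4-hydroxy-5-methyl-5-[(triethylsilyl)oxy]hexanenitrile | CC[Si](CC)(CC)OC(C)(C)[C@H](O)CCC#N
F5 | step 6 | (5R)-5-{2-[(triethylsilyl)oxy]propan-2-yl}oxolan-2-ol | CC[Si](CC)(CC)OC(C)(C)[C@H]1CCC(O)O1
F6 | step 6 | (3R)-2-methyl-2-[(triethylsilyl)oxy]hept-6-yn-3-ol | CC[Si](CC)(CC)OC(C)(C)[C@H](O)CCC#C
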